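## The problem

Baeomycesic acid (23) is a depside: two pentasubstituted benzene rings held together by a single aryl ester between the C1 carboxyl of ring A and the C4' oxygen of ring B. It has no stereocentre, so the difficulties are regiochemistry and the order of events on two crowded rings. Ring A carries in sequence the ester carbon (C1), a free phenol (C2), a formyl group (C3), a methoxy group (C4), a hydrogen (C5) and a methyl group (C6). Its two oxygens must be told apart, and C3 must be functionalised in preference to C5, which electrophilic formylation of an orsellinate-type ring does not guarantee. Ring B is a β-orcinol carboxylic acid whose C2' phenol and carboxyl must end free while its C4' oxygen is acylated. The fragile parts are: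
- the depside ester, which alkoxides and amines cleave and which can fragment once a phenoxide is generated para or ortho to it;
- the aldehyde, which is open to reduction and condensation;
- the salicylic-type acid of ring B, which decarboxylates in hot acid;
- on the way, any aryl–silicon bond flanked by oxygens, which is open to ipso-protonation.

The feature that opens the route is that the C3 formyl carbon lies between the C2 and C4 oxygens. That pattern arises when a C3–C4 aryne, flanked by an oxygen only at C2, takes up the carbon and the oxygen of a formamide. The C3–C and C4–O bonds can therefore be made together, with the C2 oxygen dictating the orientation.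

## Retrosynthesis

**23 from 22.** The three O–benzyl bonds (ester of ring B, ethers at C2 and C2') are cut last. One hydrogenolysis frees the acid and both chelated phenols without touching the depside ester. The forward step must spare the aldehyde.

**22 from 21.** The C4 O–methyl bond is cut next. In 21 the C4 hydroxyl is the only free phenol, so methylation has no regiochemical choice to make. This is simpler than selective methylation of a 2,4-dihydroxy-3-formyl ring.

**21 from 16 and 17 (key disconnection).** The C3–CHO bond and the C4–O bond are cut together, leading back to silyl triflate 16 and dimethylformamide 17.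
- Against the neighbouring cuts: electrophilic formylation of a depside would have to choose between C3 and C5 under Lewis-acidic conditions, and metalation–formylation is excluded by the two esters.
- In the forward direction fluoride releases aryne 18. The formamide oxygen adds to C4 and its carbon to C3 through benzoxete 19 and ortho-quinone methide 20. Water then gives the phenol and the aldehyde.
- The precursor is simpler: both hetero-substituents at C3 and C4 trace back to the two equivalent oxygens of a symmetric resorcinol and the carbon between them.
- The forward reaction needs oxygen to go to C4 and carbon to C3, and a substrate with no free OH that could intercept the aryne.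

**16 from 12 by way of 15, 14 and 13.** The S–O bond of the triflate, the two benzyl ether bonds and a temporary allyl ether are cut in that order.
- The triflate must go on last. A phenoxide next to the silylated carbon, once a triflate sits on its other side, can pull silicon from carbon to oxygen and expel triflate, which would form the aryne prematurely. The C2 and C2' phenols are therefore benzylated before C4 is sulfonylated.
- In triol 12 the C4 hydroxyl is the most reactive phenol, the reverse of the order needed. It is masked first as an allyl ether (13), the two chelated phenols are benzylated (14), the allyl group is removed by palladium catalysis (15), and only then is the triflate installed.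
- Each operation uses the intrinsic difference between a free phenol and a phenol hydrogen-bonded to an ester carbonyl.

**12 from 10 and 3 by way of 11.** The acetal C–O bonds are cut, then the depside ester C(=O)–O4' bond. This gives ring A acid 10 and ring B phenol 3.
- The ester is formed only after all organolithium chemistry on ring A is finished, so the route is convergent.
- Ring B needs no protection for the coupling, because its C2' hydroxyl is chelated to the benzyl ester and hindered.
- The forward step must join a 2,6-disubstituted acid to a phenol with an ortho methyl group.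
- The acetal removal must spare the aryl–silicon bond.

**10 from 4 by way of 7 and 5.** The C1–CO2H bond and the C3–Si bond are cut back to bis-acetal 5 and orcinol 4.
- Both bonds come from directed ortho-metalation.
- The first lithiation (6) takes the position between the two acetal oxygens.
- After silylation, the two remaining ring hydrogens of 7 are equivalent, so the second lithiation (8) and carboxylation (9, then 10) cannot give a regioisomer.
- Silicon is placed where metalation is easiest, and the carboxyl group where the blocked ring leaves no alternative.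

**3 from 1 by way of 2.** The benzyl ester O–C bond is cut. Commercial atraric acid 1 is saponified to acid 2, which is re-esterified at the carboxylate only. The benzyl ester is chosen so that the last step can remove it together with the benzyl ethers.

## Roads not taken

**Alternative 1:** The cut goes through ring B (C1'–C2' and C5'–C6').
- Forward key step: 4-methoxy-3-methyl-4-(trimethylsilyloxy)buta-1,3-dien-2-yl 2-(benzyloxy)-4-methoxy-6-methylbenzoate A1 would add on heating to tert-butyl but-2-ynoate A2. 1,4-Elimination of the acetal methoxy group would aromatise the adduct to tert-butyl 4-{[2-(benzyloxy)-4-methoxy-6-methylbenzoyl]oxy}-2-hydroxy-3,6-dimethylbenzoate A3.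
- Merits: ring B is built with every substituent placed by the polarity of diene and dienophile. The depside oxygen is acylated at the enol stage, so ring B needs no phenol differentiation. The C4 methoxy group is present from the start. In these respects it is cleaner than the chosen plan, which spends steps on protecting-group traffic.
- Weak points: A1 is both an enol ester and a silyl ketene acetal, and making it means deprotonating next to an acyl group that can migrate. A2 is a sluggish dienophile, and the acyloxy group lowers the reactivity of the diene.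
- The decisive gap: A3 has no formyl group. C3 would have to be formylated late, on a base- and Lewis-acid-sensitive depside, with C5 as a competing site.
- Comparison: the chosen plan answers exactly this point. The position of silicon and triflate fixes where carbon and oxygen enter ring A.

**Alternative 2:** The cut dismantles ring A completely (C1–C2, C2–C3, C4–C5, C5–C6).
- Forward key step: irradiation of benzyl 2-(benzyloxy)-4-{[(2E)-5-diazo-3-methyl-4-oxopent-2-enoyl]oxy}-3,6-dimethylbenzoate A4 would give a vinylketene by Wolff rearrangement. This would add tert-butyl[(3-methoxyprop-2-yn-1-yl)oxy]dimethylsilane A5. Four-electron opening of the vinylcyclobutenone and six-electron closure of the dienylketene would give benzyl 2-(benzyloxy)-4-{[3-(tert-butyldimethylsilyloxymethyl)-2-hydroxy-4-methoxy-6-methylbenzoyl]oxy}-3,6-dimethylbenzoate A6.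
- Merits: all six positions of ring A are set by the mechanism. The C2 phenol is free, the C4 methoxy group is in place, and the C3 carbon is one oxidation away from the aldehyde. In regiochemical certainty and in protecting-group economy on ring A this road is at least equal to the chosen one and probably better.
- Weak points: A4 is a diazoketone on an electron-poor, aryl ester-bearing enone, and its preparation and photolysis must spare that ester. A5 is a labile ynol ether, whereas the well-established partners of this benzannulation are siloxyalkynes. The ketene intermediates can acylate the phenol they produce. After the annulation, desilylation and oxidation still precede hydrogenolysis.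
- Comparison: the chosen plan uses shelf-stable aromatic intermediates and forms its two bonds at room temperature with fluoride. It pays with a longer sequence of protections.

**Alternative 3:** The cut is the C1–C6 bond of ring A.
- Forward key step: benzyl 2-hydroxy-3,6-dimethyl-4-[(3,5,7-trioxooctanoyl)oxy]benzoate A7 would cyclise by aldol attack of chain carbon 2 on the carbon 7 ketone, followed by dehydration and enolisation, to benzyl 4-[(2,4-dihydroxy-6-methylbenzoyl)oxy]-2-hydroxy-3,6-dimethylbenzoate A8.
- Merits: this is the shortest conceivable way to ring A with the depside ester already in place, and it needs no protecting group on ring A. In step count it beats the chosen plan.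
- Weak points: A7 is an aryl ester of a polyketo acid, and the aryloxide is a good leaving group. Claisen-type ring closure, lactonisation to a pyranone and acylketene formation would all expel ring B, and they compete directly with the aldol folding. A8 still lacks the C4 methyl ether and the formyl group, so the C3 against C5 formylation problem returns on a depside with free para and ortho phenols.
- Comparison: the chosen plan is longer, but the two substituents that A8 lacks are the ones its key step installs with defined orientation.

Key step: step 12

Remark: orcinol is taken in its anhydrous form; the monohydrate would be dried azeotropically before step 3.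

## Route

Step 1
Reactants: 1 methyl 2,4-dihydroxy-3,6-dimethylbenzoate (atraric acid)
Product: 2 2,4-dihydroxy-3,6-dimethylbenzoic acid
Conditions: KOH (aq, 4 M), 80 °C, argon; then 2 M HCl, 0 °C
Reagents that add atoms: potassium hydroxide, [K+].[OH-]
Why: Saponification of a salicylate-type methyl ester; in base the ring is held as phenoxide and carboxylate, and decarboxylation is avoided by acidifying cold and not heating the free acid.

Step 2
Reactants: 2 2,4-dihydroxy-3,6-dimethylbenzoic acid
Product: 3 benzyl 2,4-dihydroxy-3,6-dimethylbenzoate
Conditions: BnBr (1.05 equiv), KHCO3, DMF, 25–40 °C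
Reagents that add atoms: benzyl bromide, BrCc1ccccc1
Why: Hydrogencarbonate deprotonates only the carboxylic acid, so SN2 alkylation of the carboxylate gives the benzyl ester and leaves both phenols free; this is the usual way to benzyl esters of hydroxybenzoic acids.

Step 3
Reactants: 4 orcinol (5-methylbenzene-1,3-diol)
Product: 5 1,3-bis(methoxymethoxy)-5-methylbenzene
Conditions: NaH (2.5 equiv), MOMCl (2.4 equiv), DMF, 0 °C to 25 °C
Reagents that add atoms: chloromethyl methyl ether, COCCl
Why: Williamson-type O-alkylation of both phenoxides; the two acetals serve as directing groups for the metalations that follow.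

Step 4
Reactants: 5 1,3-bis(methoxymethoxy)-5-methylbenzene
Product: 7 [2,6-bis(methoxymethoxy)-4-methylphenyl]trimethylsilane, via aryllithium 6 (not isolated)
Conditions: n-BuLi (1.1 equiv), THF, 0 °C; then TMSCl, −78 °C to 25 °C
Reagents that add atoms: chlorotrimethylsilane, C[Si](C)(C)Cl
Why: Directed ortho-metalation at the position between the two acetal oxygens, the most acidic ring C–H, followed by silylation of 6; this sets the future C3–Si bond.

Step 5
Reactants: 7 [2,6-bis(methoxymethoxy)-4-methylphenyl]trimethylsilane
Product: 10 2,4-bis(methoxymethoxy)-6-methyl-3-(trimethylsilyl)benzoic acid, via ring A aryllithium 8 (not isolated), via lithium carboxylate 9 (not isolated)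
Conditions: s-BuLi (1.3 equiv), TMEDA, THF, −78 °C to −40 °C; CO2 (gas), −78 °C to 0 °C; cold dilute HCl to pH 4
Reagents that add atoms: carbon dioxide, O=C=O
Why: Second directed ortho-metalation with the silyl group blocking the position between the oxygens; the two remaining ring hydrogens are equivalent, so only one aryllithium 8 can form, and carboxylation gives 9, which is protonated cold to spare the acetal next to the new acid.

Step 6
Reactants: 10 2,4-bis(methoxymethoxy)-6-methyl-3-(trimethylsilyl)benzoic acid; 3 benzyl 2,4-dihydroxy-3,6-dimethylbenzoate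
Product: 11 benzyl 4-{[2,4-bis(methoxymethoxy)-6-methyl-3-(trimethylsilyl)benzoyl]oxy}-2-hydroxy-3,6-dimethylbenzoate
Conditions: EDC·HCl (1.5 equiv), DMAP (1 equiv), CH2Cl2, 25 °C
Reagents that add atoms: none
Why: Steglich esterification through the acylpyridinium ion; of the two phenols of 3 only the C4' hydroxyl is free of the hydrogen bond to the ester carbonyl, so it is acylated selectively, as in classical depside couplings.

Step 7
Reactants: 11 benzyl 4-{[2,4-bis(methoxymethoxy)-6-methyl-3-(trimethylsilyl)benzoyl]oxy}-2-hydroxy-3,6-dimethylbenzoate
Product: 12 benzyl 4-{[2,4-dihydroxy-6-methyl-3-(trimethylsilyl)benzoyl]oxy}-2-hydroxy-3,6-dimethylbenzoate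
Conditions: ZnBr2 (2.5 equiv), n-PrSH (5 equiv), CH2Cl2, 0 °C
Reagents that add atoms: none
Why: Lewis acid-assisted thiolysis of both methoxymethyl acetals under nearly neutral conditions, chosen because protic acid would risk ipso-protodesilylation of the silane between two oxygens; the esters are not touched.

Step 8
Reactants: 12 benzyl 4-{[2,4-dihydroxy-6-methyl-3-(trimethylsilyl)benzoyl]oxy}-2-hydroxy-3,6-dimethylbenzoate
Product: 13 benzyl 2-hydroxy-4-{[2-hydroxy-6-methyl-4-(prop-2-en-1-yloxy)-3-(trimethylsilyl)benzoyl]oxy}-3,6-dimethylbenzoate
Conditions: allyl bromide (1.1 equiv), K2CO3 (1.1 equiv), acetone, 25 °C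
Reagents that add atoms: allyl bromide, C=CCBr
Why: Williamson etherification; the C4 phenol of ring A is the only hydroxyl not hydrogen-bonded to an ester carbonyl and, being para to the acyl group, the most acidic, so one equivalent of base and halide alkylates it selectively, as is usual for 2,4-dihydroxybenzoates.

Step 9
Reactants: 13 benzyl 2-hydroxy-4-{[2-hydroxy-6-methyl-4-(prop-2-en-1-yloxy)-3-(trimethylsilyl)benzoyl]oxy}-3,6-dimethylbenzoate
Product: 14 benzyl 2-(benzyloxy)-4-{[2-(benzyloxy)-6-methyl-4-(prop-2-en-1-yloxy)-3-(trimethylsilyl)benzoyl]oxy}-3,6-dimethylbenzoate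
Conditions: BnBr (3 equiv), Cs2CO3 (3 equiv), n-Bu4NI (cat.), DMF, 40 °C
Reagents that add atoms: benzyl bromide, BrCc1ccccc1
Why: Williamson etherification of the two chelated phenols under more forcing conditions; no leaving group sits next to the silylated carbon at this stage, so a phenoxide beside silicon does no harm.

Step 10
Reactants: 14 benzyl 2-(benzyloxy)-4-{[2-(benzyloxy)-6-methyl-4-(prop-2-en-1-yloxy)-3-(trimethylsilyl)benzoyl]oxy}-3,6-dimethylbenzoate
Product: 15 benzyl 2-(benzyloxy)-4-{[2-(benzyloxy)-4-hydroxy-6-methyl-3-(trimethylsilyl)benzoyl]oxy}-3,6-dimethylbenzoate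
Conditions: Pd(PPh3)4 (5 mol %), morpholine (5 equiv), THF, 25 °C
Reagents that add atoms: none
Why: Tsuji–Trost-type deallylation: zerovalent palladium ionises the allyl aryl ether to a π-allyl complex that the amine captures; benzyl ethers, both esters and the aryl silane are inert.

Step 11
Reactants: 15 benzyl 2-(benzyloxy)-4-{[2-(benzyloxy)-4-hydroxy-6-methyl-3-(trimethylsilyl)benzoyl]oxy}-3,6-dimethylbenzoate
Product: 16 benzyl 2-(benzyloxy)-4-{[2-(benzyloxy)-6-methyl-4-(trifluoromethylsulfonyloxy)-3-(trimethylsilyl)benzoyl]oxy}-3,6-dimethylbenzoate
Conditions: Tf2O (1.2 equiv), pyridine (3 equiv), CH2Cl2, −78 °C to 0 °C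
Reagents that add atoms: trifluoromethanesulfonic anhydride, O=S(=O)(OS(=O)(=O)C(F)(F)F)C(F)(F)F
Why: O-Sulfonylation of the ortho-silyl phenol with a weak amine base, the standard last step towards ortho-silylaryl triflates; because both other phenols are already benzylated, no phenoxide can pull silicon towards oxygen and set off the aryne early.

Step 12
Reactants: 16 benzyl 2-(benzyloxy)-4-{[2-(benzyloxy)-6-methyl-4-(trifluoromethylsulfonyloxy)-3-(trimethylsilyl)benzoyl]oxy}-3,6-dimethylbenzoate; 17 N,N-dimethylformamide
Product: 21 benzyl 2-(benzyloxy)-4-{[2-(benzyloxy)-3-formyl-4-hydroxy-6-methylbenzoyl]oxy}-3,6-dimethylbenzoate, via ring A 3,4-aryne 18 (not isolated), via aminobenzoxete 19 (not isolated), via ortho-quinone methide 20 (not isolated)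
Conditions: CsF (3 equiv), 17 as solvent (0.05 M), 25 °C; then 1 M HCl (aq), 25 °C
Reagents that add atoms: water, O
Why: Fluoride attacks silicon at C3 and triflate leaves from C4, which should release the C3–C4 aryne 18 at room temperature without any strong base. The oxygen of 17 adds to C4, and the aryl anion formed at C3 closes on the iminium carbon in a stepwise 2+2 addition to benzoxete 19, which opens to ortho-quinone methide 20; aqueous acid hydrolyses 20 to the C4 phenol and the C3 aldehyde and carries off dimethylamine as its salt. The closest known reaction type is the insertion of arynes from ortho-silylaryl triflates into the carbonyl group of formamides with hydrolysis to salicylaldehydes, which is regioselective for 3-alkoxyarynes. The only ring closed is the transient four-membered benzoxete, formed by 4-exo attack of the aryl anion on the iminium carbon, and it does not survive into the product. No stereocentre remains, since the aminal carbon of 19 ends as the planar formyl carbon. The step needs oxygen at C4 and carbon at C3: the inductively withdrawing C2 benzyloxy group makes the remote carbon C4 the electrophilic end of the aryne and stabilises the negative charge at C3, and the same group shields C3 sterically while C4 is flanked only by hydrogen. Compound 16 has no free OH that could compete with the solvent for the aryne, both ester carbonyls are shielded by two ortho substituents against fluoride, and the acidic quench keeps the liberated amine protonated and away from the depside ester.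

Step 13
Reactants: 21 benzyl 2-(benzyloxy)-4-{[2-(benzyloxy)-3-formyl-4-hydroxy-6-methylbenzoyl]oxy}-3,6-dimethylbenzoate
Product: 22 benzyl 2-(benzyloxy)-4-{[2-(benzyloxy)-3-formyl-4-methoxy-6-methylbenzoyl]oxy}-3,6-dimethylbenzoate
Conditions: MeI (3 equiv), K2CO3 (1.5 equiv), acetone, 25 °C
Reagents that add atoms: iodomethane, CI
Why: Williamson methylation of the acidic phenol next to the formyl group; it is the only free hydroxyl in 21, so the C4 methyl ether forms without any regiochemical choice.

Step 14
Reactants: 22 benzyl 2-(benzyloxy)-4-{[2-(benzyloxy)-3-formyl-4-methoxy-6-methylbenzoyl]oxy}-3,6-dimethylbenzoate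
Product: 23 baeomycesic acid, 4-[(3-formyl-2-hydroxy-4-methoxy-6-methylbenzoyl)oxy]-2-hydroxy-3,6-dimethylbenzoic acid
Conditions: H2 (1 atm), 10% Pd/C, EtOAc, 25 °C, stopped after uptake of 3 equiv
Reagents that add atoms: none
Why: Catalytic hydrogenolysis cleaves the benzyl ester and both benzyl ethers in one operation; the electron-rich aldehyde between two oxygens, chelated once the C2 phenol is free, should survive at atmospheric pressure, as is usual for formyl-bearing depside benzyl esters.

## Compound list

1 | methyl 2,4-dihydroxy-3,6-dimethylbenzoate (atraric acid) | COC(=O)c1c(C)cc(O)c(C)c1O | starting material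
2 | 2,4-dihydroxy-3,6-dimethylbenzoic acid | Cc1cc(O)c(C)c(O)c1C(=O)O | intermediate
3 | benzyl 2,4-dihydroxy-3,6-dimethylbenzoate | Cc1cc(O)c(C)c(O)c1C(=O)OCc1ccccc1 | intermediate
4 | orcinol (5-methylbenzene-1,3-diol) | Cc1cc(O)cc(O)c1 | starting material
5 | 1,3-bis(methoxymethoxy)-5-methylbenzene | Cc1cc(OCOC)cc(OCOC)c1 | intermediate
6 | [2,6-bis(methoxymethoxy)-4-methylphenyl]lithium | [Li]c1c(OCOC)cc(C)cc1OCOC | intermediate
7 | [2,6-bis(methoxymethoxy)-4-methylphenyl]trimethylsilane | Cc1cc(OCOC)c([Si](C)(C)C)c(OCOC)c1 | intermediate
8 | [2,4-bis(methoxymethoxy)-6-methyl-3-(trimethylsilyl)phenyl]lithium | [Li]c1c(C)cc(OCOC)c([Si](C)(C)C)c1OCOC | intermediate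
9 | lithium 2,4-bis(methoxymethoxy)-6-methyl-3-(trimethylsilyl)benzoate | [Li+].[O-]C(=O)c1c(C)cc(OCOC)c([Si](C)(C)C)c1OCOC | intermediate
10 | 2,4-bis(methoxymethoxy)-6-methyl-3-(trimethylsilyl)benzoic acid | Cc1cc(OCOC)c([Si](C)(C)C)c(OCOC)c1C(=O)O | intermediate
11 | benzyl 4-{[2,4-bis(methoxymethoxy)-6-methyl-3-(trimethylsilyl)benzoyl]oxy}-2-hydroxy-3,6-dimethylbenzoate | Cc1cc(OCOC)c([Si](C)(C)C)c(OCOC)c1C(=O)Oc1cc(C)c(C(=O)OCc2ccccc2)c(O)c1C | intermediate
12 | benzyl 4-{[2,4-dihydroxy-6-methyl-3-(trimethylsilyl)benzoyl]oxy}-2-hydroxy-3,6-dimethylbenzoate | Cc1cc(O)c([Si](C)(C)C)c(O)c1C(=O)Oc1cc(C)c(C(=O)OCc2ccccc2)c(O)c1C | intermediate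
13 | benzyl 2-hydroxy-4-{[2-hydroxy-6-methyl-4-(prop-2-en-1-yloxy)-3-(trimethylsilyl)benzoyl]oxy}-3,6-dimethylbenzoate | C=CCOc1cc(C)c(C(=O)Oc2cc(C)c(C(=O)OCc3ccccc3)c(O)c2C)c(O)c1[Si](C)(C)C | intermediate
14 | benzyl 2-(benzyloxy)-4-{[2-(benzyloxy)-6-methyl-4-(prop-2-en-1-yloxy)-3-(trimethylsilyl)benzoyl]oxy}-3,6-dimethylbenzoate | C=CCOc1cc(C)c(C(=O)Oc2cc(C)c(C(=O)OCc3ccccc3)c(OCc3ccccc3)c2C)c(OCc2ccccc2)c1[Si](C)(C)C | intermediate
15 | benzyl 2-(benzyloxy)-4-{[2-(benzyloxy)-4-hydroxy-6-methyl-3-(trimethylsilyl)benzoyl]oxy}-3,6-dimethylbenzoate | Cc1cc(O)c([Si](C)(C)C)c(OCc2ccccc2)c1C(=O)Oc1cc(C)c(C(=O)OCc2ccccc2)c(OCc2ccccc2)c1C | intermediate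
16 | benzyl 2-(benzyloxy)-4-{[2-(benzyloxy)-6-methyl-4-(trifluoromethylsulfonyloxy)-3-(trimethylsilyl)benzoyl]oxy}-3,6-dimethylbenzoate | Cc1cc(OS(=O)(=O)C(F)(F)F)c([Si](C)(C)C)c(OCc2ccccc2)c1C(=O)Oc1cc(C)c(C(=O)OCc2ccccc2)c(OCc2ccccc2)c1C | intermediate
17 | N,N-dimethylformamide | CN(C)C=O | starting material
18 | benzyl 2-(benzyloxy)-4-{[2-(benzyloxy)-3,4-didehydro-6-methylbenzoyl]oxy}-3,6-dimethylbenzoate (ring A 3,4-aryne) | CC1=CC#CC(OCc2ccccc2)=C1C(=O)Oc1cc(C)c(C(=O)OCc2ccccc2)c(OCc2ccccc2)c1C | intermediate
19 | benzyl 2-(benzyloxy)-4-({[3-(benzyloxy)-2-(dimethylamino)-5-methyl-2H-1-benzoxet-4-yl]carbonyl}oxy)-3,6-dimethylbenzoate (aminobenzoxete, racemic at the aminal carbon) | Cc1cc2OC(N(C)C)c2c(OCc2ccccc2)c1C(=O)Oc1cc(C)c(C(=O)OCc2ccccc2)c(OCc2ccccc2)c1C | intermediate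
20 | benzyl 2-(benzyloxy)-4-({[2-(benzyloxy)-3-[(dimethylamino)methylidene]-6-methyl-4-oxocyclohexa-1,5-dien-1-yl]carbonyl}oxy)-3,6-dimethylbenzoate (ortho-quinone methide) | CC1=CC(=O)C(=CN(C)C)C(OCc2ccccc2)=C1C(=O)Oc1cc(C)c(C(=O)OCc2ccccc2)c(OCc2ccccc2)c1C | intermediate
21 | benzyl 2-(benzyloxy)-4-{[2-(benzyloxy)-3-formyl-4-hydroxy-6-methylbenzoyl]oxy}-3,6-dimethylbenzoate | Cc1cc(O)c(C=O)c(OCc2ccccc2)c1C(=O)Oc1cc(C)c(C(=O)OCc2ccccc2)c(OCc2ccccc2)c1C | intermediate
22 | benzyl 2-(benzyloxy)-4-{[2-(benzyloxy)-3-formyl-4-methoxy-6-methylbenzoyl]oxy}-3,6-dimethylbenzoate | COc1cc(C)c(C(=O)Oc2cc(C)c(C(=O)OCc3ccccc3)c(OCc3ccccc3)c2C)c(OCc2ccccc2)c1C=O | intermediate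
23 | baeomycesic acid, 4-[(3-formyl-2-hydroxy-4-methoxy-6-methylbenzoyl)oxy]-2-hydroxy-3,6-dimethylbenzoic acid | COc1cc(C)c(C(=O)Oc2cc(C)c(C(=O)O)c(O)c2C)c(O)c1C=O | target

## Step count and least certain steps

Total: 14 steps. Longest linear sequence: 12 steps (orcinol 4 to 23, steps 3 to 14). The ring B branch (steps 1 and 2) joins at step 6.

**Step 12 (key step).**
- What may go wrong: capture of the aryne by fluoride, by traces of water or by phenoxide formed from early product, in competition with the formamide; slow release of the aryne from a silicon atom shielded by two ortho oxygens, which would give fluoride time to attack the aryl ester; and erosion of the orientation if the remote ester perturbs the aryne.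
- Fallback: from 15 to 22, using the silicon as a placeholder for iodine. O-Methylation of 15 (iodomethane, K2CO3) would give benzyl 2-(benzyloxy)-4-{[2-(benzyloxy)-4-methoxy-6-methyl-3-(trimethylsilyl)benzoyl]oxy}-3,6-dimethylbenzoate F1. Ipso-iododesilylation with ICl in CH2Cl2 would give benzyl 2-(benzyloxy)-4-{[2-(benzyloxy)-3-iodo-4-methoxy-6-methylbenzoyl]oxy}-3,6-dimethylbenzoate F2. Iodine–magnesium exchange with iPrMgCl·LiCl at −40 °C, which hindered esters tolerate, would give the arylmagnesium chloride F3. F3 adds to 17 to give the magnesium hemiaminalate F4, and aqueous acid releases aldehyde 22, where the route is rejoined.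

**Step 5.**
- What may go wrong: deprotonation of the ring methyl group or of a silicon methyl group instead of the ring position; incomplete metalation of a site flanked by a methyl group; loss of the acetal next to the new acid during work-up.
- Fallback: from 7 to 10 by halogen–metal exchange. Bromination of 7 with N-bromosuccinimide in acetonitrile at 0 °C, at the position para to one acetal oxygen, would give [3-bromo-2,6-bis(methoxymethoxy)-4-methylphenyl]trimethylsilane F5. Bromine–lithium exchange with n-BuLi at −78 °C would give aryllithium 8, which is carboxylated as before to 9 and 10.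

**Step 7.**
- What may go wrong: ipso-protodesilylation of the electron-rich aryl–silicon bond during acetal cleavage, or cleavage that stops at a mono-acetal.
- Fallback: from 11 to 12 by exchange of the acetals for silyl ethers under buffered, non-acidic conditions. TMSOTf with excess 2,2'-bipyridyl in CH2Cl2 would convert the aryl acetals, and the free ring B phenol, into the tris(trimethylsilyl) ether benzyl 4-{[6-methyl-3-(trimethylsilyl)-2,4-bis(trimethylsilyloxy)benzoyl]oxy}-3,6-dimethyl-2-(trimethylsilyloxy)benzoate F6. Its O–Si bonds are hydrolysed by water at neutral pH to give 12.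

**Step 13.**
- What may go wrong: fragmentation of the depside ester through the phenoxide para to the acyl group (ketene-type expulsion of the ring B phenoxide), or attack of carbonate on the ester during a slow alkylation.
- Fallback: from 21 to 22 without a metal phenoxide. Methylation with trimethylsilyldiazomethane in toluene–methanol proceeds by proton transfer from the acidic, formyl-flanked phenol. This detour makes no new compound (F0).

**Step 14.**
- What may go wrong: over-reduction of the formyl group to the benzylic alcohol and on to a methyl group while the last benzyl group is being removed.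
- Fallback: from 22 to 23 by Lewis-acid debenzylation. BCl3 with pentamethylbenzene as cation scavenger in CH2Cl2 at −78 °C cleaves benzyl ethers and the benzyl ester without a reducing agent. The low temperature spares the methyl ether and the depside ester. This detour makes no new compound (F0).

## Further compounds

F1 | step 12 | benzyl 2-(benzyloxy)-4-{[2-(benzyloxy)-4-methoxy-6-methyl-3-(trimethylsilyl)benzoyl]oxy}-3,6-dimethylbenzoate | COc1cc(C)c(C(=O)Oc2cc(C)c(C(=O)OCc3ccccc3)c(OCc3ccccc3)c2C)c(OCc2ccccc2)c1[Si](C)(C)C
F2 | step 12 | benzyl 2-(benzyloxy)-4-{[2-(benzyloxy)-3-iodo-4-methoxy-6-methylbenzoyl]oxy}-3,6-dimethylbenzoate | COc1cc(C)c(C(=O)Oc2cc(C)c(C(=O)OCc3ccccc3)c(OCc3ccccc3)c2C)c(OCc2ccccc2)c1I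
F3 | step 12 | {2-(benzyloxy)-3-({3-(benzyloxy)-4-[(benzyloxy)carbonyl]-2,5-dimethylphenoxy}carbonyl)-6-methoxy-4-methylphenyl}magnesium chloride | COc1cc(C)c(C(=O)Oc2cc(C)c(C(=O)OCc3ccccc3)c(OCc3ccccc3)c2C)c(OCc2ccccc2)c1[Mg]Cl
F4 | step 12 | chloromagnesium hemiaminalate from F3 and N,N-dimethylformamide (aryl–CH(NMe2)–OMgCl) | COc1cc(C)c(C(=O)Oc2cc(C)c(C(=O)OCc3ccccc3)c(OCc3ccccc3)c2C)c(OCc2ccccc2)c1C(O[Mg]Cl)N(C)C
F5 | step 5 | [3-bromo-2,6-bis(methoxymethoxy)-4-methylphenyl]trimethylsilane | Cc1cc(OCOC)c([Si](C)(C)C)c(OCOC)c1Br
F6 | step 7 | benzyl 4-{[6-methyl-3-(trimethylsilyl)-2,4-bis(trimethylsilyloxy)benzoyl]oxy}-3,6-dimethyl-2-(trimethylsilyloxy)benzoate | Cc1cc(O[Si](C)(C)C)c([Si](C)(C)C)c(O[Si](C)(C)C)c1C(=O)Oc1cc(C)c(C(=O)OCc2ccccc2)c(O[Si](C)(C)C)c1C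
F0 | step 13 | none | none
F0 | step 14 | none | none
A1 | alternative 1 | 4-methoxy-3-methyl-4-(trimethylsilyloxy)buta-1,3-dien-2-yl 2-(benzyloxy)-4-methoxy-6-methylbenzoate | C=C(OC(=O)c1c(C)cc(OC)cc1OCc1ccccc1)C(C)=C(OC)O[Si](C)(C)C
A2 | alternative 1 | tert-butyl but-2-ynoate | CC#CC(=O)OC(C)(C)C
A3 | alternative 1 | tert-butyl 4-{[2-(benzyloxy)-4-methoxy-6-methylbenzoyl]oxy}-2-hydroxy-3,6-dimethylbenzoate | COc1cc(C)c(C(=O)Oc2cc(C)c(C(=O)OC(C)(C)C)c(O)c2C)c(OCc2ccccc2)c1
A4 | alternative 2 | benzyl 2-(benzyloxy)-4-{[(2E)-5-diazo-3-methyl-4-oxopent-2-enoyl]oxy}-3,6-dimethylbenzoate | [N-]=[N+]=CC(=O)/C(C)=C/C(=O)Oc1cc(C)c(C(=O)OCc2ccccc2)c(OCc2ccccc2)c1C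
A5 | alternative 2 | tert-butyl[(3-methoxyprop-2-yn-1-yl)oxy]dimethylsilane | COC#CCO[Si](C)(C)C(C)(C)C
A6 | alternative 2 | benzyl 2-(benzyloxy)-4-{[3-(tert-butyldimethylsilyloxymethyl)-2-hydroxy-4-methoxy-6-methylbenzoyl]oxy}-3,6-dimethylbenzoate | COc1cc(C)c(C(=O)Oc2cc(C)c(C(=O)OCc3ccccc3)c(OCc3ccccc3)c2C)c(O)c1CO[Si](C)(C)C(C)(C)C
A7 | alternative 3 | benzyl 2-hydroxy-3,6-dimethyl-4-[(3,5,7-trioxooctanoyl)oxy]benzoate | CC(=O)CC(=O)CC(=O)CC(=O)Oc1cc(C)c(C(=O)OCc2ccccc2)c(O)c1C
A8 | alternative 3 | benzyl 4-[(2,4-dihydroxy-6-methylbenzoyl)oxy]-2-hydroxy-3,6-dimethylbenzoate | Cc1cc(O)cc(O)c1C(=O)Oc1cc(C)c(C(=O)OCc2ccccc2)c(O)c1C
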